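The left-handed product stalls near 9.43% in the winter run and 11.9% in the spring run (means of the last readings), though the spring run had more reagent.

all flasks: left-handed substrate 0.025 M; right-handed substrate 0.025 M; free catalyst 0.1 mol%; impurity 3.2 µM

| flask | reagent | remark |
|---|---|---|
| winter | 0.60 equiv | run made earlier |
| spring | 0.90 equiv | run made earlier |
| flask | 1.20 equiv |  |

| run | time / min | left-handed product / % | left-handed substrate / % |
|---|---|---|---|
| winter | 0.250 | 4.3 | 44.6 |
| winter | 0.833 | 7.7 | 41.6 |
| winter | 1.33 | 9.2 | 40.3 |
| winter | 2.50 | 9.0 | 39.4 |
| winter | 3.00 | 10.1 | 39.9 |
| spring | 0.667 | 9.0 | 40.6 |
| spring | 1.33 | 11.3 | 39.7 |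
| spring | 2.00 | 11.5 | 38.6 |
| spring | 2.50 | 12.1 | 37.7 |
| spring | 3.00 | 12.0 | 38.3 |

(each reading ± 0.5 percentage points)

- free catalyst is single-handed; left-handed substrate and right-handed substrate are mirror images of each other, charged as a racemate, each of them at the stated concentration
- on the list of suspects stand: reagent + free catalyst + right-handed substrate -> free catalyst + right-handed product; reagent + free catalyst + left-handed substrate -> free catalyst + left-handed product; free catalyst + impurity -> spent catalyst; 2 reagent -> homo dimer
- no earlier run changes the charge of free catalyst; that part of a forecast is a guess

- factor on the rate of making left-handed product when 5.0% of the left-handed substrate and right-handed substrate together are converted if reagent is charged twice over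
- factor on the rate when 5.0% of the left-handed substrate and right-handed substrate together are converted if free catalyst is charged at 0.5 mol% instead

Reagent is the limiting reagent: 0.0300 M in the flask stands against 0.0500 M of substrates, less. Suppose it leaves by two routes, catalytic use and loss to homo dimer. Let p be the reagent turned into both products. The balance is then −d[reagent]/dp = 1 + [reagent]/b. Here b is the crossover [reagent], the level at which dimer loss and catalytic use run equally. It contains free catalyst and substrates, not the reagent charge. Integrated with b held fixed, [reagent] + b = ([reagent]₀ + b)·exp(−p/b), and the stall is p = b·ln(1 + [reagent]₀/b).

The spring stall over the winter stall reads 1.26. A trial b = 0.00500 M gives 1.23.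

At the asked conversion p = 0.00250 M, so [reagent] = 0.0162 M. Charged twice over, it stands 2.12 times higher, and the rate follows it.

If each impurity takes one catalyst, a charge of 0.5 mol% leaves 5.59 times as much free catalyst, and b rises with it. This reckoning then gives a rate factor of 8.62.

The weak link is b. With b at 0.00313 M the stall ratio is 1.20 and the factor 11.2. With b at 0.00833 M they are 1.27 and 7.24. The scatter of the stalls does not separate these, so that span stands around the reckoned factor.

The forecast says 2.1 and 14: “The likely cause is reagent loss by second-order dimerisation.” Its catalyst factor stands above this reckoning's.

The flask gives 2.12 and 8.24.

    reagent + free catalyst + right-handed substrate → free catalyst + right-handed product (k = 15200 /M²/s)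
    reagent + free catalyst + left-handed substrate → free catalyst + left-handed product (k = 34600 /M²/s)
    free catalyst + impurity → spent catalyst (k = 1.33 × 10⁶ /M/s)
    2 reagent → homo dimer (k = 2.37 /M/s)

At the start, dimer loss uses reagent 6.6 times as fast as the making of left-handed product. With b = 0.00500 M, the stall formula puts both products together at 19.5% of the substrates charged. At 4.00 min the flask holds 13.4% left-handed and 6.43% right-handed product. In the flask with twice the reagent, the same balance puts the time factor to that conversion between 0.471 and 0.5; that flask gives 0.485.

The data stem from a simulated flask for substances that don't exist, and the scatter is random.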